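Before you reckon anything, choose what to count: I count the second substrate, as a fraction of the starting material charged.

- grey: starting material 10 mM; second substrate 5 mM; enzyme 0.50 µM; the very flask that is asked about, followed so far
- flask: starting material 10 mM; second substrate 5.00 mM; enzyme 0.50 µM; time 30 h

grey run (percent of the starting material charged): time / h: target / % = 2.00: 43.4; 4.00: 39.5; 10.0: 38.2; 25.0: 37.9

(scatter of a reading: 0.5 percentage points)

- target that was removed still counts
- the numbers in the tables scatter by 0.5 percentage points (one standard deviation)
- additions bring no volume worth counting

* target, in percent of the starting material first charged, at 30 h
* what to do for the largest gain in target; "none" if nothing gains more than 2 percentage points (dawn / spring / dusk / winter / none)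
* target present, with what was taken out counted in, in percent of the starting material first charged, after spring
* target present, with what was taken out counted in, in percent of the starting material first charged, after winter

- dawn: at 30 h take out 90% of the target then present, then wait 30 h
- spring: at 30 h add second substrate, 100% of the amount charged, then wait 30 h
- dusk: change nothing and wait 30 h more
- winter: at 30 h add enzyme, 100% of the amount charged, then wait 30 h

In the grey run, which is the flask itself followed so far, that fraction is 50.0%. There is less second substrate than starting material, so if each target uses one second substrate, it is the limiting reagent and this fraction is the ceiling on target. The readings go from 43.4% to 37.9% and lie flat at the end, given a scatter of 0.5 percentage points.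

My assumption is that a pool is made quickly and the target then exchanges with some other form, at rates linear in target. Integrate that and you get an exponential whose end is a fixed share of the pool. So define the keep, the plateau target divided by the second substrate fraction: 0.758.

Now set the flask beside its neighbour with 2.0 mM of second substrate. The two look nearly the same, with equal starting material and enzyme, and I expect the same keep in both, so they should end apart by the size of their pools. For the flask I commit to 37.9% at 30 h. Spring adds 100% of the second substrate charged at 30 h and then waits 30 h. That doubles the pool, which gives 75.8%, and that is my choice. Dawn takes out 90% of the target and the keep then acts on the rest of the pool, which counts 46.2% with the removed part included. Dusk changes nothing and, on my reckoning, waits on the plateau for no gain. If enzyme speeds both directions of the exchange alike, the winter addition of 100% of the enzyme charged changes the time and not the keep, so it gains nothing.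

The forecast says 37.9% now, spring as best, 64% after spring and 37.8% after winter, reading the plateau as “kinetically controlled synthesis settling to a true equilibrium”. On spring it differs from my figure.

The simulation gives 37.9% now and spring as best, with a gain of 38 points. It gives 75.7% after spring and 37.9% after winter.

    starting material + enzyme ⇌ starting complex (K = 210 /M, k = 69000 /M/s)
    second substrate + starting complex ⇌ ternary complex (K = 3200 /M, k = 6.50 × 10⁵ /M/s)
    ternary complex → enzyme + target (k = 480 /min)
    target + enzyme ⇌ isomer of the product + enzyme, rate k4*[enzyme]*[target] forward; the back reaction follows from the equilibrium constant (K = 0.320, k = 9100 /M/min)

The running short of second substrate is the main reason the flask stands at 37.9%: the same run without it gives 75.8%. The keep of 0.758 is the target's share of the pool it forms with the isomer of the product. For the neighbour the second substrate fraction is 20.0%, and the keep turns that into 15.2%. The computed neighbour flask ends at 15.2%, with 4.85% as isomer of the product.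

(The readings are calculated for an exercise; noise was put on by code.)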